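**Plan**

- Retrosynthesis: the C3=C4 alkene goes back to a chroman-3-one (enol triflate reduction). Cutting C4a–C4 and C4–C3 then removes C4 and leaves a benzofuran-3(2H)-one. Further cuts are the aryl–CH2 bond at C6 (B-alkyl Suzuki), the side-chain C=C (Wittig), the C2–CH2 bond (Michael addition) and the C3–C3a and O–C2 bonds of the furanone.
- Forward order: the furanone ring is closed first, C2 is made quaternary, the enoate chain is built and the catechol arm is attached. The pyran ring then arises by one-carbon enlargement of the furanone, followed by the chromene alkene, the allylic alcohol and the free catechol.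
- Enabling feature: deleting C4 from the pyran ring (O1–C2–C3–C4–C4a–C8a) contracts it to the five-membered ring of a benzofuran-3(2H)-one with C3 as carbonyl carbon. C2 then lies between the ring oxygen and that carbonyl, where an acidic C–H allows enantioselective alkylation to the quaternary centre. Once quaternary, C2 leaves C4 as the only enolisable position after ring enlargement.
- Stereochemistry: the single stereocentre C2 (S) is set by a cinchona-ammonium phase-transfer Michael addition to acrolein and is not touched afterwards. The (E)-alkene comes from a stabilised Wittig reaction.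

Key step: step 8

Assumption: the cinchonidine-derived ammonium salt of step 3 is taken to give the (S) adduct; if the sense of induction is the opposite, its cinchonine-derived pseudoenantiomer is used under the same conditions.

**Route**

Step 1
Reactants: 1 4-bromophenol; 2 2-bromopropanoic acid (racemic)
Product: 3 2-(4-bromophenoxy)propanoic acid (racemic)
Conditions: NaOH (aq, 2.5 equiv), H2O, reflux; then aq HCl to pH 1
Reagents that add atoms: none
Why: Williamson ether synthesis in which the phenoxide of 1 displaces bromide from the carboxylate of 2 by SN2, the standard access to 2-aryloxypropanoic acids; the stereocentre is irrelevant because it is enolised later.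

Step 2
Reactants: 3 2-(4-bromophenoxy)propanoic acid (racemic)
Product: 5 5-bromo-2-methyl-1-benzofuran-3(2H)-one (racemic), via 2-(4-bromophenoxy)propanoyl chloride 4 (not isolated)
Conditions: (COCl)2, DMF (cat.), CH2Cl2, 0 °C → rt; then AlCl3 (1.5 equiv), CH2Cl2, 0 °C → rt
Reagents that add atoms: none
Why: Intramolecular Friedel–Crafts acylation in which the acylium ion from 4 attacks the position ortho to the ether oxygen (the only activated site, meta to bromine) and closes the five-membered furanone ring.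

Step 3
Reactants: 5 5-bromo-2-methyl-1-benzofuran-3(2H)-one (racemic); 6 acrolein (prop-2-enal)
Product: 7 3-[(2S)-5-bromo-2-methyl-3-oxo-2,3-dihydro-1-benzofuran-2-yl]propanal
Conditions: acrolein (1.5 equiv, slow addition), O-allyl-N-(9-anthracenylmethyl)cinchonidinium bromide (10 mol %), Cs2CO3 (0.5 equiv), toluene, –40 °C, argon
Reagents that add atoms: none
Why: Asymmetric phase-transfer Michael addition, of the type known for 2-alkyl-1-indanones and vinyl ketones under cinchona ammonium catalysis: the carbonate forms the planar, aromatic 3-oxidobenzofuran enolate of 5, the chiral ammonium cation pairs with it and shields one face of C2, and acrolein adds to the open face to set the (S) quaternary centre.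

Step 4
Reactants: 7 3-[(2S)-5-bromo-2-methyl-3-oxo-2,3-dihydro-1-benzofuran-2-yl]propanal
Product: 8 ethyl (2E)-5-[(2S)-5-bromo-2-methyl-3-oxo-2,3-dihydro-1-benzofuran-2-yl]-2-methylpent-2-enoate
Conditions: Ph3P=C(CH3)CO2Et (1.2 equiv), CH2Cl2, rt
Reagents that add atoms: ethyl 2-(triphenylphosphoranylidene)propanoate, CCOC(=O)C(C)=P(c1ccccc1)(c1ccccc1)c1ccccc1
Why: Wittig olefination with a stabilised α-methyl ylide, which reacts only with the aldehyde (the hindered aryl ketone next to the quaternary carbon is inert) and gives the (E)-trisubstituted enoate.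

Step 5
Reactants: 9 2,3-dihydroxybenzaldehyde
Product: 10 2,3-bis(tert-butyldimethylsilyloxy)benzaldehyde
Conditions: TBSCl (2.5 equiv), imidazole (5 equiv), DMF, rt
Reagents that add atoms: tert-butyldimethylsilyl chloride, CC(C)(C)[Si](C)(C)Cl
Why: Standard imidazole-promoted silylation of phenols; the silyl ethers mask the catechol against borane, base and palladium and are removed with fluoride at the end.

Step 6
Reactants: 10 2,3-bis(tert-butyldimethylsilyloxy)benzaldehyde
Product: 11 1,2-bis(tert-butyldimethylsilyloxy)-3-ethenylbenzene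
Conditions: Ph3PCH3Br (1.3 equiv), KOtBu (1.25 equiv), THF, 0 °C → rt
Reagents that add atoms: methyltriphenylphosphonium bromide, C[P+](c1ccccc1)(c1ccccc1)c1ccccc1.[Br-]
Why: Wittig methylenation of an aromatic aldehyde with the non-stabilised ylide, which aryl silyl ethers tolerate at 0 °C.

Step 7
Reactants: 11 1,2-bis(tert-butyldimethylsilyloxy)-3-ethenylbenzene; 8 ethyl (2E)-5-[(2S)-5-bromo-2-methyl-3-oxo-2,3-dihydro-1-benzofuran-2-yl]-2-methylpent-2-enoate
Product: 13 ethyl (2E)-5-[(2S)-5-[2-[2,3-bis(tert-butyldimethylsilyloxy)phenyl]ethyl]-2-methyl-3-oxo-2,3-dihydro-1-benzofuran-2-yl]-2-methylpent-2-enoate, via alkyl-9-BBN adduct 12 (not isolated)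
Conditions: 11 (1.4 equiv), 9-BBN (0.5 M in THF, 1.3 equiv), 0 °C → rt; then 8 (1.0 equiv), PdCl2(dppf)·CH2Cl2 (5 mol %), K3PO4 (3 M aq), THF, 45 °C
Reagents that add atoms: none
Why: B-alkyl Suzuki–Miyaura coupling in which 9-BBN places boron on the terminal carbon of the styrene and the primary alkyl group is transferred from the borate to the arylpalladium bromide formed from 8 and zerovalent palladium; aqueous K3PO4 in THF is mild enough for the non-enolisable ketone, the enoate and the aryl silyl ethers.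

Step 8
Reactants: 13 ethyl (2E)-5-[(2S)-5-[2-[2,3-bis(tert-butyldimethylsilyloxy)phenyl]ethyl]-2-methyl-3-oxo-2,3-dihydro-1-benzofuran-2-yl]-2-methylpent-2-enoate
Product: 15 ethyl (2E)-5-[(2S)-6-[2-[2,3-bis(tert-butyldimethylsilyloxy)phenyl]ethyl]-2-methyl-3-oxo-3,4-dihydro-2H-chromen-2-yl]-2-methylpent-2-enoate, via α-silyl chroman-3-one 14 (not isolated)
Conditions: Me3SiCHN2 (2 M in hexanes, 1.5 equiv), BF3·OEt2 (1.5 equiv), CH2Cl2, –78 → –30 °C; then 1 M HCl, THF, 0 °C
Reagents that add atoms: trimethylsilyldiazomethane, C[Si](C)(C)C=[N+]=[N-]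
Why: Proposed new method: the BF3-bound ketone of 13 is attacked at C3 by the diazo carbon, and the resulting β-oxido diazonium loses N2 with a 1,2-shift of the electron-rich aryl carbon C3a (ortho to the ring oxygen) onto the new carbon, which becomes C4 between C4a and the carbonyl; the closest known reaction type is the Lewis-acid-promoted trimethylsilyldiazomethane homologation of 1-indanones, 1-tetralones and cycloalkanones, which has not been described for benzofuran-3(2H)-ones. The six-membered pyranone ring is formed by enlargement of the furanone through migration of a ring bond, not by a cyclisation. No stereocentre remains from the step (the silyl-bearing C4 of 14 is lost on protodesilylation), and the quaternary C2 (S), which cannot enolise and does not migrate, is carried through unchanged. The step needs attack at the ketone and not at the trisubstituted enoate, and a single insertion: the first should follow from Lewis acid activation of the strained, Lewis-basic ketone at –78 °C, where dipolar cycloaddition to the enoate is slow, and the second from the bulky silyl group of 14 (or its O-silyl enol ether after a Brook shift), which blocks a further addition. The direction of migration is not critical, because a shift of C2 (with retention) would give the chroman-4-one, whose enol triflate leads to the same C3=C4 alkene in steps 9 and 10.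

Step 9
Reactants: 15 ethyl (2E)-5-[(2S)-6-[2-[2,3-bis(tert-butyldimethylsilyloxy)phenyl]ethyl]-2-methyl-3-oxo-3,4-dihydro-2H-chromen-2-yl]-2-methylpent-2-enoate
Product: 17 ethyl (2E)-5-[(2S)-6-[2-[2,3-bis(tert-butyldimethylsilyloxy)phenyl]ethyl]-2-methyl-3-[(trifluoromethanesulfonyl)oxy]-2H-chromen-2-yl]-2-methylpent-2-enoate, via potassium enolate 16 (not isolated)
Conditions: crude 15, KN(SiMe3)2 (1.1 equiv), THF, –78 °C; then PhNTf2 (1.2 equiv), –78 → 0 °C
Reagents that add atoms: N-phenylbis(trifluoromethanesulfonimide), O=S(=O)(N(c1ccccc1)S(=O)(=O)C(F)(F)F)C(F)(F)F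
Why: Enol triflate formation: C2 is quaternary, so the base can remove only the benzylic C4–H next to the ketone (far more acidic than the γ-hydrogens of the enoate), and O-sulfonylation of the enolate fixes the C3=C4 double bond.

Step 10
Reactants: 17 ethyl (2E)-5-[(2S)-6-[2-[2,3-bis(tert-butyldimethylsilyloxy)phenyl]ethyl]-2-methyl-3-[(trifluoromethanesulfonyl)oxy]-2H-chromen-2-yl]-2-methylpent-2-enoate
Product: 18 ethyl (2E)-5-[(2S)-6-[2-[2,3-bis(tert-butyldimethylsilyloxy)phenyl]ethyl]-2-methyl-2H-chromen-2-yl]-2-methylpent-2-enoate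
Conditions: Pd(OAc)2 (5 mol %), PPh3 (10 mol %), HCO2H (2 equiv), Et3N (3 equiv), THF, 60 °C
Reagents that add atoms: none
Why: Palladium-catalysed formate reduction of an enol triflate (Cacchi reduction): oxidative addition of zerovalent palladium into the C–O bond, exchange of triflate for formate, loss of CO2 and C–H reductive elimination give the 2H-chromene without touching the enoate or C2.

Step 11
Reactants: 18 ethyl (2E)-5-[(2S)-6-[2-[2,3-bis(tert-butyldimethylsilyloxy)phenyl]ethyl]-2-methyl-2H-chromen-2-yl]-2-methylpent-2-enoate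
Product: 19 (2E)-5-[(2S)-6-[2-[2,3-bis(tert-butyldimethylsilyloxy)phenyl]ethyl]-2-methyl-2H-chromen-2-yl]-2-methylpent-2-en-1-ol
Conditions: i-Bu2AlH (2.5 equiv), CH2Cl2, –78 → 0 °C; aq potassium sodium tartrate
Reagents that add atoms: none
Why: 1,2-Reduction of the α,β-unsaturated ester with i-Bu2AlH gives the (E)-allylic alcohol with the alkene geometry intact, while the chromene and the silyl ethers are inert.

Step 12
Reactants: 19 (2E)-5-[(2S)-6-[2-[2,3-bis(tert-butyldimethylsilyloxy)phenyl]ethyl]-2-methyl-2H-chromen-2-yl]-2-methylpent-2-en-1-ol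
Product: 20 3-[2-[(2S)-2-[(3E)-5-hydroxy-4-methylpent-3-en-1-yl]-2-methyl-2H-chromen-6-yl]ethyl]benzene-1,2-diol
Conditions: Bu4NF (2.5 equiv), AcOH (2.5 equiv), THF, 0 °C, argon
Reagents that add atoms: none
Why: Fluoride cleavage of the two aryl silyl ethers; the acetic acid buffer and exclusion of air should keep the liberated catechol from oxidising and spare the chromene and the allylic alcohol.

**Compound list**

1 | 4-bromophenol | Oc1ccc(Br)cc1 | starting material
2 | 2-bromopropanoic acid (racemic) | CC(Br)C(=O)O | starting material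
3 | 2-(4-bromophenoxy)propanoic acid (racemic) | CC(Oc1ccc(Br)cc1)C(=O)O | intermediate
4 | 2-(4-bromophenoxy)propanoyl chloride (racemic) | CC(Oc1ccc(Br)cc1)C(Cl)=O | intermediate (not isolated)
5 | 5-bromo-2-methyl-1-benzofuran-3(2H)-one (racemic) | CC1Oc2ccc(Br)cc2C1=O | intermediate
6 | acrolein (prop-2-enal) | C=CC=O | starting material
7 | 3-[(2S)-5-bromo-2-methyl-3-oxo-2,3-dihydro-1-benzofuran-2-yl]propanal | O=CCC[C@@]1(C)C(=O)c2cc(Br)ccc2O1 | intermediate
8 | ethyl (2E)-5-[(2S)-5-bromo-2-methyl-3-oxo-2,3-dihydro-1-benzofuran-2-yl]-2-methylpent-2-enoate | CCOC(=O)/C(C)=C/CC[C@@]1(C)C(=O)c2cc(Br)ccc2O1 | intermediate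
9 | 2,3-dihydroxybenzaldehyde | O=Cc1cccc(O)c1O | starting material
10 | 2,3-bis(tert-butyldimethylsilyloxy)benzaldehyde | O=Cc1cccc(O[Si](C)(C)C(C)(C)C)c1O[Si](C)(C)C(C)(C)C | intermediate
11 | 1,2-bis(tert-butyldimethylsilyloxy)-3-ethenylbenzene | C=Cc1cccc(O[Si](C)(C)C(C)(C)C)c1O[Si](C)(C)C(C)(C)C | intermediate
12 | 9-[2-[2,3-bis(tert-butyldimethylsilyloxy)phenyl]ethyl]-9-borabicyclo[3.3.1]nonane | CC(C)(C)[Si](C)(C)Oc1cccc(CCB2C3CCCC2CCC3)c1O[Si](C)(C)C(C)(C)C | intermediate (not isolated)
13 | ethyl (2E)-5-[(2S)-5-[2-[2,3-bis(tert-butyldimethylsilyloxy)phenyl]ethyl]-2-methyl-3-oxo-2,3-dihydro-1-benzofuran-2-yl]-2-methylpent-2-enoate | CCOC(=O)/C(C)=C/CC[C@@]1(C)C(=O)c2cc(CCc3cccc(O[Si](C)(C)C(C)(C)C)c3O[Si](C)(C)C(C)(C)C)ccc2O1 | intermediate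
14 | ethyl (2E)-5-[(2S)-6-[2-[2,3-bis(tert-butyldimethylsilyloxy)phenyl]ethyl]-2-methyl-3-oxo-4-(trimethylsilyl)-3,4-dihydro-2H-chromen-2-yl]-2-methylpent-2-enoate (both C4 epimers) | CCOC(=O)/C(C)=C/CC[C@@]1(C)C(=O)C([Si](C)(C)C)c2cc(CCc3cccc(O[Si](C)(C)C(C)(C)C)c3O[Si](C)(C)C(C)(C)C)ccc2O1 | intermediate (not isolated)
15 | ethyl (2E)-5-[(2S)-6-[2-[2,3-bis(tert-butyldimethylsilyloxy)phenyl]ethyl]-2-methyl-3-oxo-3,4-dihydro-2H-chromen-2-yl]-2-methylpent-2-enoate | CCOC(=O)/C(C)=C/CC[C@@]1(C)C(=O)Cc2cc(CCc3cccc(O[Si](C)(C)C(C)(C)C)c3O[Si](C)(C)C(C)(C)C)ccc2O1 | intermediate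
16 | potassium (2S)-6-[2-[2,3-bis(tert-butyldimethylsilyloxy)phenyl]ethyl]-2-[(3E)-5-ethoxy-4-methyl-5-oxopent-3-en-1-yl]-2-methyl-2H-chromen-3-olate | CCOC(=O)/C(C)=C/CC[C@@]1(C)C([O-])=Cc2cc(CCc3cccc(O[Si](C)(C)C(C)(C)C)c3O[Si](C)(C)C(C)(C)C)ccc2O1.[K+] | intermediate (not isolated)
17 | ethyl (2E)-5-[(2S)-6-[2-[2,3-bis(tert-butyldimethylsilyloxy)phenyl]ethyl]-2-methyl-3-[(trifluoromethanesulfonyl)oxy]-2H-chromen-2-yl]-2-methylpent-2-enoate | CCOC(=O)/C(C)=C/CC[C@@]1(C)C(OS(=O)(=O)C(F)(F)F)=Cc2cc(CCc3cccc(O[Si](C)(C)C(C)(C)C)c3O[Si](C)(C)C(C)(C)C)ccc2O1 | intermediate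
18 | ethyl (2E)-5-[(2S)-6-[2-[2,3-bis(tert-butyldimethylsilyloxy)phenyl]ethyl]-2-methyl-2H-chromen-2-yl]-2-methylpent-2-enoate | CCOC(=O)/C(C)=C/CC[C@@]1(C)C=Cc2cc(CCc3cccc(O[Si](C)(C)C(C)(C)C)c3O[Si](C)(C)C(C)(C)C)ccc2O1 | intermediate
19 | (2E)-5-[(2S)-6-[2-[2,3-bis(tert-butyldimethylsilyloxy)phenyl]ethyl]-2-methyl-2H-chromen-2-yl]-2-methylpent-2-en-1-ol | C/C(=C\CC[C@@]1(C)C=Cc2cc(CCc3cccc(O[Si](C)(C)C(C)(C)C)c3O[Si](C)(C)C(C)(C)C)ccc2O1)CO | intermediate
20 | 3-[2-[(2S)-2-[(3E)-5-hydroxy-4-methylpent-3-en-1-yl]-2-methyl-2H-chromen-6-yl]ethyl]benzene-1,2-diol | C/C(=C\CC[C@@]1(C)C=Cc2cc(CCc3cccc(O)c3O)ccc2O1)CO | target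

**Step count and risks**

Total step count: 12. Longest linear sequence: 10 steps (1 → 3 → 5 → 7 → 8 → 13 → 15 → 17 → 18 → 19 → 20); steps 5 and 6 form the two-step side branch that joins in step 7.

Steps most likely to fail:

1. Step 8 (proposed new method). The ortho-alkoxy aryl ketone may add the diazoalkane sluggishly, the betaine may close to the epoxide instead of rearranging, or a second insertion may follow the first. The fallback sets out from 13 and returns at 15 by a stepwise Tiffeneau–Demjanov sequence built from known reactions. Corey–Chaykovsky methylenation of the ketone (Me3SI, KN(SiMe3)2, THF, –10 °C) would give the spiro[benzofuran-3,2'-oxirane] F1. Opening at the CH2 terminus with NaN3/NH4Cl (aq EtOH, 65 °C) would give the 3-(azidomethyl)-3-hydroxy-2,3-dihydrobenzofuran F2. Staudinger reduction (PPh3, THF/H2O) would give the 3-(aminomethyl)-3-hydroxy-2,3-dihydrobenzofuran F3. Diazotisation with NaNO2 in aqueous AcOH at 0 °C should then expand the ring by the same aryl shift to 15.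

2. Step 3. Facial selectivity at the planar enolate under ion-pair control may be poor, or acrolein may polymerise under base. The fallback sets out from 5 and returns at 7. O-Acylation of the sodium enolate (NaN(SiMe3)2, THF, –78 °C, allyl chloroformate) would give 5-bromo-2-methyl-1-benzofuran-3-yl prop-2-en-1-yl carbonate F4. Decarboxylative asymmetric allylic alkylation (Pd2(dba)3, the enantiomer of the DACH-phenyl Trost ligand that leads to the (S) ketone, toluene, rt, where oxidative addition to the aryl bromide does not compete) should give (2S)-5-bromo-2-methyl-2-(prop-2-en-1-yl)-1-benzofuran-3(2H)-one F5. Hydroboration with 9-BBN (THF, 0 °C) to the alkyl-9-borabicyclo[3.3.1]nonane F6 and oxidation with NaBO3·4H2O would give (2S)-5-bromo-2-(3-hydroxypropyl)-2-methyl-1-benzofuran-3(2H)-one F7. Dess–Martin oxidation then gives 7.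

3. Step 2. The α-aryloxy acylium ion may lose carbon monoxide faster than it closes onto the bromine-deactivated ring. The fallback sets out from 1 and returns at 5. Acylation with propanoyl chloride (Et3N, CH2Cl2) would give 4-bromophenyl propanoate F8. Fries rearrangement (AlCl3, neat, 140 °C; the para position is blocked) would give 1-(5-bromo-2-hydroxyphenyl)propan-1-one F9. α-Bromination with CuBr2 (EtOAc/CHCl3, reflux) would give 2-bromo-1-(5-bromo-2-hydroxyphenyl)propan-1-one F10. Intramolecular O-alkylation (NaOAc, EtOH, reflux) then closes the furanone to 5.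

**Further compounds**

F1 | step 8 | ethyl (2E)-5-[(2S)-5-[2-[2,3-bis(tert-butyldimethylsilyloxy)phenyl]ethyl]-2-methyl-2H-spiro[1-benzofuran-3,2'-oxiran]-2-yl]-2-methylpent-2-enoate (both epimers at the spiro carbon) | CCOC(=O)/C(C)=C/CC[C@@]1(C)C2(CO2)c3cc(CCc4cccc(O[Si](C)(C)C(C)(C)C)c4O[Si](C)(C)C(C)(C)C)ccc3O1
F2 | step 8 | ethyl (2E)-5-[(2S)-3-(azidomethyl)-5-[2-[2,3-bis(tert-butyldimethylsilyloxy)phenyl]ethyl]-3-hydroxy-2-methyl-2,3-dihydro-1-benzofuran-2-yl]-2-methylpent-2-enoate (both C3 epimers) | CCOC(=O)/C(C)=C/CC[C@@]1(C)C(O)(CN=[N+]=[N-])c2cc(CCc3cccc(O[Si](C)(C)C(C)(C)C)c3O[Si](C)(C)C(C)(C)C)ccc2O1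
F3 | step 8 | ethyl (2E)-5-[(2S)-3-(aminomethyl)-5-[2-[2,3-bis(tert-butyldimethylsilyloxy)phenyl]ethyl]-3-hydroxy-2-methyl-2,3-dihydro-1-benzofuran-2-yl]-2-methylpent-2-enoate (both C3 epimers) | CCOC(=O)/C(C)=C/CC[C@@]1(C)C(O)(CN)c2cc(CCc3cccc(O[Si](C)(C)C(C)(C)C)c3O[Si](C)(C)C(C)(C)C)ccc2O1
F4 | step 3 | 5-bromo-2-methyl-1-benzofuran-3-yl prop-2-en-1-yl carbonate | C=CCOC(=O)Oc1c(C)oc2ccc(Br)cc12
F5 | step 3 | (2S)-5-bromo-2-methyl-2-(prop-2-en-1-yl)-1-benzofuran-3(2H)-one | C=CC[C@@]1(C)C(=O)c2cc(Br)ccc2O1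
F6 | step 3 | (2S)-2-[3-(9-borabicyclo[3.3.1]nonan-9-yl)propyl]-5-bromo-2-methyl-1-benzofuran-3(2H)-one | B1(CCC[C@@]2(C)C(=O)c3cc(Br)ccc3O2)C4CCCC1CCC4
F7 | step 3 | (2S)-5-bromo-2-(3-hydroxypropyl)-2-methyl-1-benzofuran-3(2H)-one | OCCC[C@@]1(C)C(=O)c2cc(Br)ccc2O1
F8 | step 2 | 4-bromophenyl propanoate | CCC(=O)Oc1ccc(Br)cc1
F9 | step 2 | 1-(5-bromo-2-hydroxyphenyl)propan-1-one | CCC(=O)c1cc(Br)ccc1O
F10 | step 2 | 2-bromo-1-(5-bromo-2-hydroxyphenyl)propan-1-one (racemic) | CC(Br)C(=O)c1cc(Br)ccc1O
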